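**Retrosynthetic overview**
1. Target 21 ⇐ C6–O bond: copper-catalysed γ-aroyloxylation of the silyl dienol ether of bicyclic β,γ-enone 16 with diaroyl peroxide 18 (new reaction, last step; sets C6).
2. 16 ⇐ ring-closing metathesis (C6=C7) of diene 15; the seven-membered ring is formed second, onto the existing cyclopentane.
3. 15 ⇐ Weinreb amide diol 12 by crotyl Grignard addition and selective acetylation.
4. 12 ⇐ enone 9: the C4–O bond by conjugate borylation/oxidation, the C2 carbinol by hydroxyl-directed reduction.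
5. 9 ⇐ 2-methylcyclopent-2-enone 1 (the five-membered ring is bought): asymmetric vinyl addition/enolate alkylation sets C5 and C1, then dehydrogenation and isopropyl installation.

Assumption: daucane numbering is used as shorthand (C1 = CH3-bearing ring-fusion carbon, C2 = CH–OAc, C3 = CH2, C4 = C(OH)(i-Pr), C5 = ring-fusion CH, C6–C10 = rest of the seven-membered ring, C9 = C=O; β = face of the C1 methyl); the target SMILES is read as (1S,2S,4R,5R,6R); C8 in 14–16 is an inconsequential epimer mixture.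

**Step 1**
Reactants: 1 2-methylcyclopent-2-en-1-one; 2 vinylmagnesium bromide; 3 2-bromo-N-methoxy-N-methylacetamide
Product: 5 N-methoxy-N-methyl-2-[(1S,5S)-1-methyl-2-oxo-5-vinylcyclopentyl]acetamide, via bromomagnesium enolate 4 (not isolated)
Conditions: CuBr·SMe2 (5 mol%), (R)-1-[(SP)-2-(diphenylphosphino)ferrocenyl]ethyldicyclohexylphosphine (6 mol%), t-BuOMe, −78 °C; then 3, DMPU, THF, −30 to 0 °C
Reagents that add atoms: none
Why: Copper-catalysed asymmetric conjugate addition (ligand enantiomer chosen to give 5S) sets C5, and the tetrasubstituted magnesium enolate is alkylated anti to the new vinyl group, so the quaternary C1 carries CH2C(O) trans and CH3 cis to vinyl (three-component conjugate addition–enolate trapping).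

**Step 2**
Reactants: 5 N-methoxy-N-methyl-2-[(1S,5S)-1-methyl-2-oxo-5-vinylcyclopentyl]acetamide
Product: 6 N-methoxy-N-methyl-2-[(1S,5R)-1-methyl-2-oxo-5-vinylcyclopent-3-en-1-yl]acetamide
Conditions: IBX, DMSO/PhF, 70 °C
Reagents that add atoms: none
Why: IBX α,β-dehydrogenation (Nicolaou oxidation) can only involve the CH2–CH2 side because the other α-carbon is quaternary, and both stereocentres are untouched.

**Step 3**
Reactants: 6 N-methoxy-N-methyl-2-[(1S,5R)-1-methyl-2-oxo-5-vinylcyclopent-3-en-1-yl]acetamide; 7 isopropylmagnesium chloride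
Product: 9 N-methoxy-N-methyl-2-[(1S,5R)-1-methyl-2-oxo-4-(propan-2-yl)-5-vinylcyclopent-3-en-1-yl]acetamide, via silyl enol ether 8 (not isolated)
Conditions: 7, CuBr·SMe2 (10 mol%), Me3SiCl, THF, −78 °C; then Pd(OAc)2 (10 mol%), O2 (1 atm), DMSO, 25 °C
Reagents that add atoms: none
Why: Copper-catalysed 1,4-addition with in situ silylation followed by Saegusa–Ito oxidation (catalytic divalent palladium, O2) restores the enone, so the net result is β-isopropylation and the transient stereocentre is erased.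

**Step 4**
Reactants: 9 N-methoxy-N-methyl-2-[(1S,5R)-1-methyl-2-oxo-4-(propan-2-yl)-5-vinylcyclopent-3-en-1-yl]acetamide
Product: 11 2-[(1S,4R,5S)-4-hydroxy-1-methyl-2-oxo-4-(propan-2-yl)-5-vinylcyclopentyl]-N-methoxy-N-methylacetamide, via boryl ketone 10 (not isolated)
Conditions: B2pin2, CuCl (5 mol%), 1,3-bis(2,4,6-trimethylphenyl)imidazolium chloride (6 mol%), NaOt-Bu (15 mol%), MeOH (2 equiv), THF, 25 °C; then 30% H2O2, pH 7 phosphate buffer, 0 °C
Reagents that add atoms: hydrogen peroxide OO
Why: Copper-catalysed conjugate borylation puts Bpin on the β-carbon from the face opposite the neighbouring vinyl group, and stereoretentive C–B oxidation forms the tertiary C–O bond with OH trans to vinyl.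

**Step 5**
Reactants: 11 2-[(1S,4R,5S)-4-hydroxy-1-methyl-2-oxo-4-(propan-2-yl)-5-vinylcyclopentyl]-N-methoxy-N-methylacetamide
Product: 12 2-[(1S,2S,4R,5S)-2,4-dihydroxy-1-methyl-4-(propan-2-yl)-5-vinylcyclopentyl]-N-methoxy-N-methylacetamide
Conditions: Me4NBH(OAc)3, MeCN/AcOH 1:1, −20 °C
Reagents that add atoms: none
Why: Evans–Saksena reduction: the tertiary hydroxyl binds the acetoxyborohydride and delivers hydride to its own face of the ketone, giving the anti (trans) 1,3-diol with the new hydroxyl cis to the ring methyl.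

**Step 6**
Reactants: 12 2-[(1S,2S,4R,5S)-2,4-dihydroxy-1-methyl-4-(propan-2-yl)-5-vinylcyclopentyl]-N-methoxy-N-methylacetamide; 13 but-2-enylmagnesium chloride
Product: 14 1-[(1S,2S,4R,5S)-2,4-dihydroxy-1-methyl-4-(propan-2-yl)-5-vinylcyclopentyl]-3-methylpent-4-en-2-one
Conditions: 13 (3.5 equiv), THF, −78 to −20 °C; sat. NH4Cl, 0 °C
Reagents that add atoms: none
Why: Weinreb ketone synthesis; the allylic Grignard reagent reacts through its γ-carbon to give the α-methyl β,γ-unsaturated ketone, the chelated tetrahedral intermediate prevents over-addition, and the new C–H stereocentre (mixture) becomes sp2 in step 10.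

**Step 7**
Reactants: 14 1-[(1S,2S,4R,5S)-2,4-dihydroxy-1-methyl-4-(propan-2-yl)-5-vinylcyclopentyl]-3-methylpent-4-en-2-one
Product: 15 (1S,2S,3S,4R)-4-hydroxy-2-methyl-2-(3-methyl-2-oxopent-4-en-1-yl)-4-(propan-2-yl)-3-vinylcyclopentyl acetate
Conditions: Ac2O, pyridine, DMAP (5 mol%), CH2Cl2, 0 °C
Reagents that add atoms: acetic anhydride CC(=O)OC(C)=O
Why: DMAP-catalysed acylation is selective for the secondary over the hindered tertiary hydroxyl and installs the acetate with retention.

**Step 8**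
Reactants: 15 (1S,2S,3S,4R)-4-hydroxy-2-methyl-2-(3-methyl-2-oxopent-4-en-1-yl)-4-(propan-2-yl)-3-vinylcyclopentyl acetate
Product: 16 (1S,2S,4R,5S)-2-acetoxy-4-hydroxydauc-6-en-9-one
Conditions: second-generation Grubbs catalyst RuCl2(=CHPh)(PCy3)(1,3-dimesitylimidazolidin-2-ylidene) (5 mol%), CH2Cl2 (5 mM), 40 °C
Reagents that add atoms: none
Why: Ring-closing metathesis of the two monosubstituted alkenes releases ethene and closes the seven-membered ring, trans-fused because vinyl and the ketone side chain were set trans in step 1.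

**Step 9**
Reactants: 17 4-acetoxybenzoic acid (2 equiv)
Product: 18 bis(4-acetoxybenzoyl) peroxide
Conditions: DCC (2.0 equiv), anhydrous H2O2 in Et2O (1.0 equiv; 17 : H2O2 = 2 : 1), CH2Cl2, 0 °C
Reagents that add atoms: hydrogen peroxide OO; 4-acetoxybenzoic acid (second molecule of 17) CC(=O)Oc1ccc(cc1)C(=O)O
Why: Carbodiimide activation of two molecules of the acid and acylation of both oxygens of one molecule of hydrogen peroxide is the standard diacyl peroxide synthesis, and the base-free conditions leave the aryl acetates intact.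

**Step 10**
Reactants: 16 (1S,2S,4R,5S)-2-acetoxy-4-hydroxydauc-6-en-9-one; 18 bis(4-acetoxybenzoyl) peroxide
Product: 21 2β-acetoxy-4α-hydroxy-6α-(4-hydroxybenzoyloxy)dauc-7-en-9-one (target), via silyl dienol ether 19 (not isolated), via silylated aryl acetate 20 (not isolated)
Conditions: Me3SiOTf (2.5 equiv), Et3N (3 equiv), CH2Cl2, 0 °C, pentane filtration; then 18 (1.3 equiv), Cu(MeCN)4PF6 (10 mol%), 4,4′-di-tert-butyl-2,2′-bipyridine (12 mol%), MeCN/CH2Cl2, −20 °C; then K2CO3 (0.2 equiv), MeOH, 0 °C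
Reagents that add atoms: none
Why: Proposed new method: monovalent copper cleaves the O–O bond of 18 to an aroyloxy–copper species (a trivalent copper bis-carboxylate, or a divalent copper carboxylate plus an aroyloxyl radical), which is attacked by the electron-rich C6 terminus of the 9-silyloxy-6,8-diene; C–O bond formation with transfer of Me3Si to the second carboxylate occurs at the γ-carbon rather than at the methyl-bearing α-carbon C8 (which would give a quaternary centre and no conjugation), and from the α-face, anti to the β-oriented C1 methyl and C4 isopropyl groups, setting C6 as R; mild methanolysis then removes the phenolic acetate and the silyl ether but not the hindered alkyl acetate or the benzoate; the closest known reaction types are peracid oxidation of silyl dienol ethers to γ-hydroxy enones (vinylogous Rubottom oxidation), α-benzoyloxylation of enamines and enol derivatives with dibenzoyl peroxide, and Kharasch–Sosnovsky copper carboxylate transfer.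

**Compound list**
1 | 2-methylcyclopent-2-en-1-one | CC1=CCCC1=O | starting material
2 | vinylmagnesium bromide | C=C[Mg]Br | starting material
3 | 2-bromo-N-methoxy-N-methylacetamide | CON(C)C(=O)CBr | starting material
4 | bromomagnesium enolate of (S)-2-methyl-3-vinylcyclopentanone | C=C[C@@H]1CCC(O[Mg]Br)=C1C | intermediate
5 | N-methoxy-N-methyl-2-[(1S,5S)-1-methyl-2-oxo-5-vinylcyclopentyl]acetamide (vinyl cis to CH3) | O=C1CC[C@@H](C=C)[C@]1(C)CC(=O)N(C)OC | intermediate
6 | N-methoxy-N-methyl-2-[(1S,5R)-1-methyl-2-oxo-5-vinylcyclopent-3-en-1-yl]acetamide | O=C1C=C[C@@H](C=C)[C@]1(C)CC(=O)N(C)OC | intermediate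
7 | isopropylmagnesium chloride | CC(C)[Mg]Cl | starting material
8 | trimethylsilyl enol ether of the isopropyl adduct of 6 (i-Pr trans to vinyl) | C[Si](C)(C)OC1=C[C@H](C(C)C)[C@@H](C=C)[C@]1(C)CC(=O)N(C)OC | intermediate
9 | N-methoxy-N-methyl-2-[(1S,5R)-1-methyl-2-oxo-4-(propan-2-yl)-5-vinylcyclopent-3-en-1-yl]acetamide | O=C1C=C(C(C)C)[C@@H](C=C)[C@]1(C)CC(=O)N(C)OC | intermediate
10 | β-(pinacolboryl) ketone from 9 (Bpin trans to vinyl) | O=C1C[C@@](B2OC(C)(C)C(C)(C)O2)(C(C)C)[C@@H](C=C)[C@]1(C)CC(=O)N(C)OC | intermediate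
11 | 2-[(1S,4R,5S)-4-hydroxy-1-methyl-2-oxo-4-(propan-2-yl)-5-vinylcyclopentyl]-N-methoxy-N-methylacetamide | O=C1C[C@@](O)(C(C)C)[C@@H](C=C)[C@]1(C)CC(=O)N(C)OC | intermediate
12 | 2-[(1S,2S,4R,5S)-2,4-dihydroxy-1-methyl-4-(propan-2-yl)-5-vinylcyclopentyl]-N-methoxy-N-methylacetamide | O[C@H]1C[C@@](O)(C(C)C)[C@@H](C=C)[C@]1(C)CC(=O)N(C)OC | intermediate
13 | but-2-enylmagnesium chloride | CC=CC[Mg]Cl | starting material
14 | 1-[(1S,2S,4R,5S)-2,4-dihydroxy-1-methyl-4-(propan-2-yl)-5-vinylcyclopentyl]-3-methylpent-4-en-2-one (epimers at the CH–CH3 carbon) | O[C@H]1C[C@@](O)(C(C)C)[C@@H](C=C)[C@]1(C)CC(=O)C(C)C=C | intermediate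
15 | (1S,2S,3S,4R)-4-hydroxy-2-methyl-2-(3-methyl-2-oxopent-4-en-1-yl)-4-(propan-2-yl)-3-vinylcyclopentyl acetate | CC(=O)O[C@H]1C[C@@](O)(C(C)C)[C@@H](C=C)[C@]1(C)CC(=O)C(C)C=C | intermediate
16 | (1S,2S,4R,5S)-2-acetoxy-4-hydroxydauc-6-en-9-one (C8 epimers; trans-fused) | CC(=O)O[C@H]1C[C@@](O)(C(C)C)[C@H]2C=CC(C)C(=O)C[C@]12C | intermediate
17 | 4-acetoxybenzoic acid | CC(=O)Oc1ccc(cc1)C(=O)O | starting material
18 | bis(4-acetoxybenzoyl) peroxide | CC(=O)Oc1ccc(cc1)C(=O)OOC(=O)c1ccc(OC(C)=O)cc1 | intermediate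
19 | 2β-acetoxy-4α,9-bis(trimethylsilyloxy)dauca-6,8-diene | CC(=O)O[C@H]1C[C@@](O[Si](C)(C)C)(C(C)C)[C@H]2C=CC(C)=C(O[Si](C)(C)C)C[C@]12C | intermediate
20 | 2β-acetoxy-6α-(4-acetoxybenzoyloxy)-4α-(trimethylsilyloxy)dauc-7-en-9-one | CC(=O)O[C@H]1C[C@@](O[Si](C)(C)C)(C(C)C)[C@H]2[C@H](OC(=O)c3ccc(OC(C)=O)cc3)C=C(C)C(=O)C[C@]12C | intermediate
21 | (1S,2S,4R,5R,6R)-2β-acetoxy-4α-hydroxy-6α-(4-hydroxybenzoyloxy)dauc-7-en-9-one, CNP0087181.1 | CC(=O)O[C@H]1C[C@@](O)(C(C)C)[C@H]2[C@H](OC(=O)c3ccc(O)cc3)C=C(C)C(=O)C[C@]12C | target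

**Step count and weak points**
Total steps: 10. Longest linear sequence: 9 (steps 1–8 and 10; step 9 makes the reagent 18).

Step 1 is at risk because copper-catalysed asymmetric addition of a vinyl Grignard reagent to an α-methyl cyclopentenone, with alkylation of the hindered enolate, may give low ee or yield. The fallback sets out from 2 and comes back at 9. Reagent 2 is converted with B(OMe)3 and then aqueous KHF2 into potassium vinyltrifluoroborate F1. Hayashi–Miyaura addition of F1 to commercial cyclopent-2-enone ([RhCl(C8H12)]2, BINAP enantiomer as required, toluene/H2O) gives (R)-3-vinylcyclopentanone F2. LiN(i-Pr)2/Me3SiCl gives the silyl enol ether on the side remote from the vinyl group, (R)-trimethyl[(4-vinylcyclopent-1-en-1-yl)oxy]silane F3, and Saegusa–Ito oxidation (Pd(OAc)2, O2, DMSO) gives (R)-4-vinylcyclopent-2-enone F4. Copper-catalysed addition of 7 with Me3SiCl gives the trimethylsilyl enol ether of trans-3-isopropyl-4-vinylcyclopentanone F5, which is oxidised in the same way to (R)-3-isopropyl-4-vinylcyclopent-2-enone F6. LiN(i-Pr)2 then MeI gives trans-3-isopropyl-5-methyl-4-vinylcyclopent-2-enone F7, and a second deprotonation followed by 3 alkylates anti to the vinyl group to give 9.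

Step 4 is at risk because the β,β-disubstituted enone is hindered and its doubly allylic γ-hydrogen is base-sensitive. The fallback sets out from 9 and comes back at 11. Weitz–Scheffer epoxidation (30% H2O2, LiOH cat., MeOH, −10 °C; attack anti to vinyl) gives the α-epoxy ketone F8. Reductive opening at the α-carbon with PhSeNa, made from (PhSe)2 and NaBH4 in EtOH/AcOH, gives 11.

Step 10 is the new reaction. The risks are α- versus γ-attack, the face of attack at C6 (six-membered dienol ethers are known to react syn to an angular methyl, and the C4 silyloxy group lies on the α-face), and side reactions of the peroxide. The fallback uses known chemistry, sets out from 16 and comes back at 21. Silyl dienol ether 19, made as in step 10, is oxidised with mCPBA (vinylogous Rubottom oxidation) and desilylated on acidic work-up to 2β-acetoxy-4α,6α-dihydroxydauc-7-en-9-one F9. Steglich esterification of F9 with 17 (DCC, DMAP, CH2Cl2) gives 2β-acetoxy-6α-(4-acetoxybenzoyloxy)-4α-hydroxydauc-7-en-9-one F10. K2CO3 (cat.) in MeOH at 0 °C removes only the phenolic acetate to give 21.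

**Further compounds**
F1 | step 1 | potassium vinyltrifluoroborate | [K+].F[B-](F)(F)C=C
F2 | step 1 | (R)-3-vinylcyclopentanone | O=C1CC[C@@H](C=C)C1
F3 | step 1 | (R)-trimethyl[(4-vinylcyclopent-1-en-1-yl)oxy]silane | C[Si](C)(C)OC1=CC[C@@H](C=C)C1
F4 | step 1 | (R)-4-vinylcyclopent-2-en-1-one | O=C1C=C[C@@H](C=C)C1
F5 | step 1 | trimethylsilyl enol ether of trans-3-isopropyl-4-vinylcyclopentanone | C[Si](C)(C)OC1=C[C@H](C(C)C)[C@@H](C=C)C1
F6 | step 1 | (R)-3-isopropyl-4-vinylcyclopent-2-en-1-one | O=C1C=C(C(C)C)[C@@H](C=C)C1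
F7 | step 1 | trans-3-isopropyl-5-methyl-4-vinylcyclopent-2-en-1-one | O=C1C=C(C(C)C)[C@@H](C=C)[C@@H]1C
F8 | step 4 | α-epoxy ketone of 9 (epoxide trans to vinyl) | O=C1[C@@H]2O[C@]2(C(C)C)[C@@H](C=C)[C@]1(C)CC(=O)N(C)OC
F9 | step 10 | 2β-acetoxy-4α,6α-dihydroxydauc-7-en-9-one | CC(=O)O[C@H]1C[C@@](O)(C(C)C)[C@H]2[C@H](O)C=C(C)C(=O)C[C@]12C
F10 | step 10 | 2β-acetoxy-6α-(4-acetoxybenzoyloxy)-4α-hydroxydauc-7-en-9-one | CC(=O)O[C@H]1C[C@@](O)(C(C)C)[C@H]2[C@H](OC(=O)c3ccc(OC(C)=O)cc3)C=C(C)C(=O)C[C@]12C
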